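**Remark on the chemistry:** the target is read as labd-7-ene-2α,15-diol 15-[(Z)-p-coumarate] of the normal labdane series (2S,5S,9S,10S,13S); labdane numbering is used for all intermediates, and every (Z)-cinnamoyl compound is assumed to be handled with exclusion of light.

## Analysis of the target

The target is a bicyclic labdane: a trans-fused decalin (ring A C1–C5/C10, ring B C5–C10) with a trisubstituted C7=C8 alkene bearing the C17 methyl group, a gem-dimethyl C4 and an angular methyl group on quaternary C10. Its C9 side chain (C11–C16) ends in a C15 ester of (Z)-p-coumaric acid. Four of the five stereocentres lie on the decalin and are fixed relative to each other: H5 and H9 are axial on the α face, the C20 methyl group is axial on the β face, and the C2 hydroxyl is equatorial (2α), trans to C20. The fifth, C13 (S), is four bonds away from the ring and cannot be controlled from it. The sensitive groups are the (Z)-cinnamate (goes to E under light, acyl-transfer catalysts or base), the free phenol, and the C7=C8 alkene (moves to C8=C9 under acid). The hard points are the quaternary C10 beside the gem-dimethyl C4, the relay of absolute configuration from C2 to C5, C9 and C10, the remote C13, the position of the alkene, and acylation of the primary C15 hydroxyl beside the secondary C2 hydroxyl with the (Z) geometry intact. The strategy rests on two recognitions: ring A with its C2 carbinol, C4 gem-dimethyl group and C10 methyl group is the hydroxylated trimethylcyclohexene of the 3-hydroxy-ionone series, and C9 with C11–C16 is the chain of (S)-citronellol. Once these two chiral-pool pieces are joined through C5–C6, only the C9–C10 bond of ring B is left to make.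

## Retrosynthetic reasoning

**C15–O ester bond.** The target 26 is first traced to its phenol silyl ether 25, then cut at the ester on the alkyl side, giving the diol 19 and the (Z)-acid 24. Cutting the O–alkyl bond (Mitsunobu) means the acid is never activated as an acyl donor, which is the usual cause of Z→E leakage. It also discriminates the two hydroxyls: displacement at C2 would need backside attack along the β-axial direction, which the axial methyl groups on C4 and C10 block.

**Cα=Cβ of the cinnamate.** The (Z)-alkene of 24 is traced to the alkyne of 23, so that the geometry comes from syn addition of hydrogen and not from a photostationary mixture. 23 goes back through the acetylide 22 to the dibromoalkene 21 and the commercial aldehyde 20. This branch is short and off the main line.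

**Acetates.** 19 comes from the diacetate 18 by methanolysis. The acetates are there only because the ring-forming step needs oxygen substituents that survive superacid.

**C9–C10 bond (key disconnection).** Cutting C9–C10 of 18 opens ring B and gives the monocyclic diene 17, in which ring A is intact and the chain carries an (E)-C8=C9 alkene. This bond is chosen because it is the only bond that separates the two chiral-pool pieces once C5–C6 is in place. Forward, protonation of the C5=C10 alkene must produce the C10 cation, C9 must add to it through a chair, and the C8 cation must lose H7. One step then makes the quaternary centre and three stereocentres under the control of C2.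

**Oxygen protecting groups.** 17 is traced to the bis-silyl ether 15 through the diol 16. Silyl ethers are needed for the enolate and ylide chemistry that builds the fragments, but they would not survive superacid, so they are exchanged in one operation just before the key step.

**C5–C6 bond.** 15 is cut between the ring carbon C5 and C6 into the enol triflate 6 and the diene 13, joined forward through the alkylborane 14 by a B-alkyl Suzuki–Miyaura coupling. This cut puts the tetrasubstituted C5=C10 alkene in place regiospecifically (it is the enol double bond of the ketone). It also leaves the (E)-C8=C9 alkene to be made earlier by a stabilised ylide.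

**Ring A piece.** 6 comes from the silyloxy ketone 4 through its enolate 5; only C6 of the ketone can be deprotonated. 4 comes from (4R,6R)-actinol 3, which is made from ketoisophorone 1 through (6R)-levodione 2 by two reductions. The C6 centre serves only to set C4 and is erased in 6.

**Chain piece.** 13 comes from the enal 12 by methylenation. 12 comes from the aldehyde 10 and the stabilised ylide 11, which fixes the (E) geometry that later becomes the C9 configuration. 10 comes from the silyl ether 8 of (S)-citronellol 7 by ozonolysis through the ozonide 9. C13 is bought and never touched.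

## Alternatives that were turned down

**Alternative 1:** Both rings are disconnected at once, at C5–C10 and C8–C9, back to the open-chain triene ester A1, which has a (E)-3-methyl enoate at one end and a 2-silyloxydiene at the other. Forward, heating A1 would give the decalin A2 by an intramolecular Diels–Alder reaction, setting C5, C8, C9 and C10.
- For it: two rings and two bonds in a neutral thermal step. The C7 oxygen of A2 marks unambiguously where the alkene must end up (ketone, enol triflate, reduction). On alkene regiocontrol this is stronger than the chosen route.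
- Against it: the dienophile is a β,β-disubstituted enoate and the diene terminus sits on the quaternary C4, so the cycloaddition is slow and needs temperatures at which a silyl enol ether is at risk. Facial and endo/exo control would rest on one silyloxy centre in a flexible four-atom tether. C8 is set and then destroyed. C2 must come from asymmetric synthesis. After the cycloaddition the whole C12–C16 chain with C13 still has to be attached to a C11 ester next to quaternary C10.
- Comparison: the chosen route has the full carbon skeleton and both chiral-pool centres in place before ring closure and needs three steps after 18 on the main line.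

**Alternative 2:** Ring A is disconnected at C3–C4, back to the pinane-type ketone A3, which carries a propargyl group and the methyl group on C10 and the side chain on C9. Forward, acid activation of the C8 ketone would break the strained C4–C7 cyclobutane bond. The C4 cation would be captured by the alkyne terminus, and hydration would give the diketone A4.
- For it: C5, C9 and C10 are held by a rigid chiral-pool bicycle. The C8 ketone allows the C7=C8 alkene and the C17 methyl group to be installed regiospecifically by enol triflate chemistry. On this point it is stronger than the chosen route.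
- Against it: the cascade is unprecedented as a whole and needs a 6-endo-dig closure through an endocyclic vinyl cation. A4 has two ketones to differentiate. Hydride reduction of the C2 ketone should come from the α face (the β face carries two axial methyl groups) and give the wrong, axial 2β-alcohol, so a thermodynamic reduction would be needed. The benzyl ether must later be removed in the presence of an alkene.
- Comparison: in the chosen route the C2 configuration is bought, is never a ketone, and itself directs the ring closure; the price is a termination step controlled by kinetics and not by a functional group.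

**Alternative 3:** Ring B is disconnected at C9–C10 and C7–C8, back to the dienyl but-2-ynoate A5, in which the alkynoate is tethered through the C2 oxygen. Forward, heating A5 would add the C10=C5–C6=C7 diene to the alkyne and give the bridged dienyl lactone A6, creating quaternary C10.
- For it: the tether ties the new C10 centre to C2 intramolecularly, so the facial selectivity at C10 is more rigorously secured than in the chosen route.
- Against it: ester tethers resist the s-cis arrangement needed, and the diene terminus is fully substituted. A6 is at the wrong oxidation level twice: the C5=C6 alkene must be reduced to 5α-H although the lactone bridge lies on the α face, and the conjugated C8=C9 alkene must be moved to C7=C8 while C9 is set. C11 is a carboxyl carbon, so C12–C16 and C13 are still missing.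
- Comparison: the chosen route sets C5, C9 and C10 and places the alkene in the same step that makes the C9–C10 bond, with the side chain already present.

Key step: step 11

## Route

Step 1
Reactants: 1 ketoisophorone (2,6,6-trimethylcyclohex-2-ene-1,4-dione)
Product: 2 (6R)-2,2,6-trimethylcyclohexane-1,4-dione ((6R)-levodione)
Conditions: baker's yeast (Saccharomyces cerevisiae), sucrose, H2O, 30 °C
Reagents that add atoms: none
Why: Enzymatic conjugate reduction of the enedione C=C bond (ene-reductase of yeast) should set the methyl-bearing carbon as R; this centre only relays configuration to C4 and is erased in step 4.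

Step 2
Reactants: 2 (6R)-levodione
Product: 3 (4R,6R)-4-hydroxy-2,2,6-trimethylcyclohexan-1-one ((4R,6R)-actinol)
Conditions: H2, Raney Ni, MeOH, rt; recrystallisation
Reagents that add atoms: none
Why: Chemoselective catalytic hydrogenation of the unhindered C4 carbonyl (C1 is shielded by three α-methyl groups); hydrogen should arrive anti to the axial C2 methyl group and give mainly the trans alcohol. The cis isomer is removed by crystallisation, because after step 4 it would lead to the enantiomer of 6.

Step 3
Reactants: 3 (4R,6R)-actinol
Product: 4 (4R,6R)-4-[(tert-butyldimethylsilyl)oxy]-2,2,6-trimethylcyclohexan-1-one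
Conditions: TBSCl, imidazole, DMF, rt
Reagents that add atoms: tert-butyldimethylsilyl chloride, CC(C)(C)[Si](C)(C)Cl
Why: Standard silylation of a secondary alcohol; a silyl ether is needed because the next step uses a lithium amide base.

Step 4
Reactants: 4 (4R,6R)-4-[(tert-butyldimethylsilyl)oxy]-2,2,6-trimethylcyclohexan-1-one
Product: 6 (4R)-4-[(tert-butyldimethylsilyl)oxy]-2,6,6-trimethylcyclohex-1-en-1-yl trifluoromethanesulfonate, via lithium enolate 5 (not isolated)
Conditions: LiN(i-Pr)2 (LDA), THF, −78 °C; then PhNTf2, −78 °C to rt
Reagents that add atoms: N-phenylbis(trifluoromethanesulfonimide), O=S(=O)(N(c1ccccc1)S(=O)(=O)C(F)(F)F)C(F)(F)F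
Why: Enol triflate formation; only C6 carries an α-hydrogen, so a single tetrasubstituted enolate forms and is O-triflated. C6 becomes sp2 and C4 (R) is untouched.

Step 5
Reactants: 7 (S)-citronellol ((3S)-3,7-dimethyloct-6-en-1-ol)
Product: 8 tert-butyl{[(3S)-3,7-dimethyloct-6-en-1-yl]oxy}dimethylsilane
Conditions: TBSCl, imidazole, DMF, rt
Reagents that add atoms: tert-butyldimethylsilyl chloride, CC(C)(C)[Si](C)(C)Cl
Why: Standard silylation of the primary alcohol; the silyl ether survives the ylide, borane and basic coupling steps that follow.

Step 6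
Reactants: 8 tert-butyl{[(3S)-3,7-dimethyloct-6-en-1-yl]oxy}dimethylsilane
Product: 10 (4S)-6-[(tert-butyldimethylsilyl)oxy]-4-methylhexanal, via secondary ozonide 9 (not isolated)
Conditions: O3, CH2Cl2, −78 °C; then PPh3, −78 °C to rt
Reagents that add atoms: ozone, [O-][O+]=O
Why: Ozonolysis with reductive work-up of the only alkene; the C13 centre is remote and unaffected.

Step 7
Reactants: 10 (4S)-6-[(tert-butyldimethylsilyl)oxy]-4-methylhexanal; 11 2-(triphenylphosphoranylidene)propanal
Product: 12 (2E,6S)-8-[(tert-butyldimethylsilyl)oxy]-2,6-dimethyloct-2-enal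
Conditions: toluene, 80 °C
Reagents that add atoms: none
Why: Wittig olefination with a stabilised ylide, which should give the (E)-2-methyl enal; this fixes the C8=C9 geometry that later sets C9.

Step 8
Reactants: 12 (2E,6S)-8-[(tert-butyldimethylsilyl)oxy]-2,6-dimethyloct-2-enal
Product: 13 tert-butyl{[(3S,6E)-3,7-dimethylnona-6,8-dien-1-yl]oxy}dimethylsilane
Conditions: Ph3PCH3Br, KOt-Bu, THF, 0 °C
Reagents that add atoms: methyltriphenylphosphonium bromide, C[P+](c1ccccc1)(c1ccccc1)c1ccccc1.[Br-]
Why: Wittig methylenation of the enal by 1,2-addition; the trisubstituted (E)-alkene is not touched.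

Step 9
Reactants: 13 tert-butyl{[(3S,6E)-3,7-dimethylnona-6,8-dien-1-yl]oxy}dimethylsilane; 6 (4R)-4-[(tert-butyldimethylsilyl)oxy]-2,6,6-trimethylcyclohex-1-en-1-yl trifluoromethanesulfonate
Product: 15 (2R,8E,13S)-2,15-bis[(tert-butyldimethylsilyl)oxy]-9,10-secolabda-5(10),8-diene, via B-alkyl-9-BBN adduct 14 (not isolated)
Conditions: 9-BBN, THF, 0 °C to rt; then 6, Pd(dppf)Cl2, K3PO4 (aq), DMF, 60 °C
Reagents that add atoms: none
Why: 9-BBN should hydroborate only the terminal monosubstituted alkene of the diene (boron on C6). B-alkyl Suzuki–Miyaura coupling with the enol triflate then forms C5–C6 and places the tetrasubstituted C5=C10 alkene regiospecifically.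

Step 10
Reactants: 15 (2R,8E,13S)-2,15-bis[(tert-butyldimethylsilyl)oxy]-9,10-secolabda-5(10),8-diene
Product: 17 (2R,8E,13S)-9,10-secolabda-5(10),8-diene-2,15-diyl diacetate, via seco-diol 16 (not isolated)
Conditions: Bu4NF (TBAF), THF, rt to 40 °C; then pyridine, Ac2O, DMAP (cat.), rt
Reagents that add atoms: acetic anhydride, CC(=O)OC(C)=O
Why: Fluoride desilylation followed by acetylation in the same flask; acetates are installed because they are inert when protonated in superacid, whereas silyl ethers would be cleaved.

Step 11
Reactants: 17 (2R,8E,13S)-9,10-secolabda-5(10),8-diene-2,15-diyl diacetate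
Product: 18 labd-7-ene-2α,15-diyl diacetate
Conditions: FSO3H (10 equiv), 2-nitropropane, −78 °C; then Et3N, −78 °C to rt
Reagents that add atoms: none
Why: The superacid protonates the tetrasubstituted C5=C10 alkene reversibly at C5 to give the tertiary C10 cation, while both acetates are held as protonated, non-nucleophilic carboxonium ions. C9 of the (E)-C8=C9 alkene then adds to C10 (6-endo-trig cation–olefin closure of ring B through a chair), and the tertiary C8 cation loses H7 to give the C7=C8 alkene. The closest known reaction type is the fluorosulfonic or chlorosulfonic acid cyclisation of ionone-derived monocyclic polyenes to trans-fused drimane and labdane bicycles, which tolerates acetates. C5 is set by the protonation, which is reversible, so ring closure should drain the epimer whose C6 tether is equatorial. C10 is set because C9 then approaches along the equatorial direction of ring A, leaving the C20 methyl group axial and the fusion trans. C9 is set by the (E) geometry, which puts C11 equatorial (9β) and H9 axial. The absolute sense comes from C2: its acetoxy group stays equatorial because the axial site is flanked by the axial C4 methyl group and the developing axial C20 methyl group, so C20 ends trans to the C2 oxygen. The step also needs regioselective termination; loss of the axial H7, antiperiplanar to the empty orbital at C8, is the kinetic path at −78 °C, and the cold amine quench is meant to prevent equilibration to the 8(9) and 8(17) isomers.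

Step 12
Reactants: 18 labd-7-ene-2α,15-diyl diacetate
Product: 19 labd-7-ene-2α,15-diol
Conditions: K2CO3, MeOH, rt
Reagents that add atoms: none
Why: Base-catalysed transesterification removes both acetates; the C7=C8 alkene is stable to base.

Step 13
Reactants: 20 4-[(tert-butyldimethylsilyl)oxy]benzaldehyde
Product: 21 tert-butyl[4-(2,2-dibromoethenyl)phenoxy]dimethylsilane
Conditions: CBr4, PPh3, CH2Cl2, 0 °C
Reagents that add atoms: carbon tetrabromide, BrC(Br)(Br)Br
Why: First stage of the Corey–Fuchs sequence (dibromo-olefination of an aryl aldehyde); the aryl silyl ether is stable under these neutral conditions.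

Step 14
Reactants: 21 tert-butyl[4-(2,2-dibromoethenyl)phenoxy]dimethylsilane
Product: 23 3-{4-[(tert-butyldimethylsilyl)oxy]phenyl}prop-2-ynoic acid, via lithium acetylide 22 (not isolated)
Conditions: n-BuLi (2.2 equiv), THF, −78 °C; then CO2; then 1 M HCl, 0 °C
Reagents that add atoms: carbon dioxide, O=C=O
Why: Second stage of the Corey–Fuchs sequence (bromine–lithium exchange, Fritsch–Buttenberg–Wiechell rearrangement, deprotonation) followed by carboxylation of the acetylide.

Step 15
Reactants: 23 3-{4-[(tert-butyldimethylsilyl)oxy]phenyl}prop-2-ynoic acid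
Product: 24 (Z)-3-{4-[(tert-butyldimethylsilyl)oxy]phenyl}prop-2-enoic acid
Conditions: H2 (1 atm), Pd/CaCO3 poisoned with Pb(OAc)2 (Lindlar catalyst), quinoline, EtOAc, rt, dark
Reagents that add atoms: none
Why: Lindlar semi-hydrogenation; syn addition of hydrogen to the alkyne gives the (Z)-cinnamic acid, so the geometry is set by mechanism.

Step 16
Reactants: 19 labd-7-ene-2α,15-diol; 24 (Z)-3-{4-[(tert-butyldimethylsilyl)oxy]phenyl}prop-2-enoic acid
Product: 25 labd-7-ene-2α,15-diol 15-[(Z)-4-(tert-butyldimethylsilyloxy)cinnamate]
Conditions: PPh3, DIAD, THF, 0 °C to rt, dark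
Reagents that add atoms: none
Why: Mitsunobu esterification activates the primary C15 alcohol and not the acid, so no acyl intermediate can isomerise the (Z)-alkene. The C2 hydroxyl should not react, because inversion there would need attack along the β-axial direction blocked by the axial C4 and C10 methyl groups.

Step 17
Reactants: 25 labd-7-ene-2α,15-diol 15-[(Z)-4-(tert-butyldimethylsilyloxy)cinnamate]
Product: 26 labd-7-ene-2α,15-diol 15-[(Z)-p-coumarate] (CNP0301213.1)
Conditions: Bu4NF (TBAF), AcOH, THF, 0 °C, dark
Reagents that add atoms: none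
Why: Fluoride cleavage of the aryl silyl ether; the acetic acid buffer keeps the phenol protonated, so the ester and the (Z)-alkene are not exposed to phenoxide or free base.

## Compound list

1 | ketoisophorone (2,6,6-trimethylcyclohex-2-ene-1,4-dione) | CC1=CC(=O)CC(C)(C)C1=O | starting material
2 | (6R)-2,2,6-trimethylcyclohexane-1,4-dione ((6R)-levodione) | C[C@@H]1CC(=O)CC(C)(C)C1=O | intermediate
3 | (4R,6R)-4-hydroxy-2,2,6-trimethylcyclohexan-1-one ((4R,6R)-actinol) | C[C@@H]1C[C@@H](O)CC(C)(C)C1=O | intermediate
4 | (4R,6R)-4-[(tert-butyldimethylsilyl)oxy]-2,2,6-trimethylcyclohexan-1-one | C[C@@H]1C[C@@H](O[Si](C)(C)C(C)(C)C)CC(C)(C)C1=O | intermediate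
5 | lithium (4R)-4-[(tert-butyldimethylsilyl)oxy]-2,6,6-trimethylcyclohex-1-en-1-olate (not isolated) | [Li]OC1=C(C)C[C@@H](O[Si](C)(C)C(C)(C)C)CC1(C)C | intermediate
6 | (4R)-4-[(tert-butyldimethylsilyl)oxy]-2,6,6-trimethylcyclohex-1-en-1-yl trifluoromethanesulfonate | O=S(=O)(OC1=C(C)C[C@@H](O[Si](C)(C)C(C)(C)C)CC1(C)C)C(F)(F)F | intermediate
7 | (S)-citronellol ((3S)-3,7-dimethyloct-6-en-1-ol) | OCC[C@@H](C)CCC=C(C)C | starting material
8 | tert-butyl{[(3S)-3,7-dimethyloct-6-en-1-yl]oxy}dimethylsilane | CC(C)(C)[Si](C)(C)OCC[C@@H](C)CCC=C(C)C | intermediate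
9 | 5-{(3S)-5-[(tert-butyldimethylsilyl)oxy]-3-methylpentyl}-3,3-dimethyl-1,2,4-trioxolane (not isolated) | CC(C)(C)[Si](C)(C)OCC[C@@H](C)CCC1OOC(C)(C)O1 | intermediate
10 | (4S)-6-[(tert-butyldimethylsilyl)oxy]-4-methylhexanal | CC(C)(C)[Si](C)(C)OCC[C@@H](C)CCC=O | intermediate
11 | 2-(triphenylphosphoranylidene)propanal | CC(C=O)=P(c1ccccc1)(c1ccccc1)c1ccccc1 | starting material
12 | (2E,6S)-8-[(tert-butyldimethylsilyl)oxy]-2,6-dimethyloct-2-enal | CC(C)(C)[Si](C)(C)OCC[C@@H](C)CC/C=C(\C)C=O | intermediate
13 | tert-butyl{[(3S,6E)-3,7-dimethylnona-6,8-dien-1-yl]oxy}dimethylsilane | CC(C)(C)[Si](C)(C)OCC[C@@H](C)CC/C=C(\C)C=C | intermediate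
14 | 9-{(3E,7S)-9-[(tert-butyldimethylsilyl)oxy]-3,7-dimethylnon-3-en-1-yl}-9-borabicyclo[3.3.1]nonane (not isolated) | CC(C)(C)[Si](C)(C)OCC[C@@H](C)CC/C=C(\C)CCB1C2CCCC1CCC2 | intermediate
15 | (2R,8E,13S)-2,15-bis[(tert-butyldimethylsilyl)oxy]-9,10-secolabda-5(10),8-diene | CC(C)(C)[Si](C)(C)OCC[C@@H](C)CC/C=C(\C)CCC1=C(C)C[C@@H](O[Si](C)(C)C(C)(C)C)CC1(C)C | intermediate
16 | (2R,8E,13S)-9,10-secolabda-5(10),8-diene-2,15-diol (not isolated) | OCC[C@@H](C)CC/C=C(\C)CCC1=C(C)C[C@@H](O)CC1(C)C | intermediate
17 | (2R,8E,13S)-9,10-secolabda-5(10),8-diene-2,15-diyl diacetate (key-step precursor) | CC(=O)OCC[C@@H](C)CC/C=C(\C)CCC1=C(C)C[C@@H](OC(C)=O)CC1(C)C | intermediate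
18 | labd-7-ene-2α,15-diyl diacetate (key-step product) | CC1=CC[C@H]2C(C)(C)C[C@H](OC(C)=O)C[C@]2(C)[C@H]1CC[C@H](C)CCOC(C)=O | intermediate
19 | labd-7-ene-2α,15-diol | CC1=CC[C@H]2C(C)(C)C[C@H](O)C[C@]2(C)[C@H]1CC[C@H](C)CCO | intermediate
20 | 4-[(tert-butyldimethylsilyl)oxy]benzaldehyde | CC(C)(C)[Si](C)(C)Oc1ccc(C=O)cc1 | starting material
21 | tert-butyl[4-(2,2-dibromoethenyl)phenoxy]dimethylsilane | CC(C)(C)[Si](C)(C)Oc1ccc(C=C(Br)Br)cc1 | intermediate
22 | lithium {4-[(tert-butyldimethylsilyl)oxy]phenyl}acetylide (not isolated) | [Li]C#Cc1ccc(O[Si](C)(C)C(C)(C)C)cc1 | intermediate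
23 | 3-{4-[(tert-butyldimethylsilyl)oxy]phenyl}prop-2-ynoic acid | OC(=O)C#Cc1ccc(O[Si](C)(C)C(C)(C)C)cc1 | intermediate
24 | (Z)-3-{4-[(tert-butyldimethylsilyl)oxy]phenyl}prop-2-enoic acid | OC(=O)/C=C\c1ccc(O[Si](C)(C)C(C)(C)C)cc1 | intermediate
25 | labd-7-ene-2α,15-diol 15-[(Z)-4-(tert-butyldimethylsilyloxy)cinnamate] | CC1=CC[C@H]2C(C)(C)C[C@H](O)C[C@]2(C)[C@H]1CC[C@H](C)CCOC(=O)/C=C\c1ccc(O[Si](C)(C)C(C)(C)C)cc1 | intermediate
26 | labd-7-ene-2α,15-diol 15-[(Z)-p-coumarate] (CNP0301213.1) | CC1=CC[C@H]2C(C)(C)C[C@H](O)C[C@]2(C)[C@H]1CC[C@H](C)CCOC(=O)/C=C\c1ccc(O)cc1 | target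

## Step count and least certain steps

Total step count: 17. Longest linear sequence: 10 steps (steps 5–12, 16 and 17 from 7; equally steps 1–4, 9–12, 16 and 17 from 1).

**Step 11 (key step).** Most likely to go wrong is the termination: proton loss from the C8 cation toward the C17 methyl group or toward C9 instead of C7, because all three protons are accessible and the exocyclic and tetrasubstituted alkenes are not disfavoured thermodynamically. Reversible protonation of the C8=C9 alkene before ring closure could also erode the (E) geometry and with it the C9 configuration. The fallback fixes the alkene position by enol triflate chemistry instead of by proton loss. It sets out from 17, which is cyclised and quenched as before. The exocyclic isomer labd-8(17)-ene-2α,15-diyl diacetate F1, the expected main by-product, is separated on AgNO3-impregnated silica and ozonised (O3; then Me2S) to 17-nor-8-oxolabdane-2α,15-diyl diacetate F2. Kinetic enolisation toward the less hindered C7 (KN(SiMe3)2, PhNTf2, THF, −78 °C) gives 2α,15-diacetoxy-17-norlabd-7-en-8-yl trifluoromethanesulfonate F3. Methylation by Suzuki–Miyaura coupling (trimethylboroxine, Pd(dppf)Cl2, K3PO4) returns to the route at 18.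

**Step 9.** Most likely to go wrong is slow transmetalation of the bulky B-alkyl-9-BBN to the crowded alkenylpalladium intermediate (flanked by the C4 gem-dimethyl and C10 methyl groups), with hydrolysis of the triflate and β-hydride elimination taking over. The fallback leaves the hindered sp2 carbon alone and makes the neighbouring C6–C7 bond by sulfone alkylation; it sets out from 6 and 12 and returns at 15.
- Ring side: methoxycarbonylation of 6, in which only the small CO has to reach the metal (Pd(OAc)2, PPh3, CO, MeOH, Et3N, DMF), gives methyl (4R)-4-[(tert-butyldimethylsilyl)oxy]-2,6,6-trimethylcyclohex-1-ene-1-carboxylate F4. Reduction with i-Bu2AlH gives {(4R)-4-[(tert-butyldimethylsilyl)oxy]-2,6,6-trimethylcyclohex-1-en-1-yl}methanol F5. CBr4/PPh3 gives the allylic bromide F6, and PhSO2Na in DMF gives the allylic phenyl sulfone F7.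
- Chain side: NaBH4/CeCl3 reduces 12 to (2E,6S)-8-[(tert-butyldimethylsilyl)oxy]-2,6-dimethyloct-2-en-1-ol F8, and CBr4/PPh3 converts it into the allylic bromide F9.
- Coupling: deprotonation of F7 with n-BuLi and alkylation with F9 gives the C6 phenylsulfonyl derivative of 15, F10. Reduction with LiBHEt3 and catalytic Pd(dppp)Cl2 removes the sulfonyl group, with hydride delivered to the less substituted C6 terminus, and gives 15.

**Step 16.** Most likely to go wrong is incomplete chemoselectivity: some activation of the C2 hydroxyl (leading to elimination) or stalling of the esterification of the primary alcohol before full conversion. The fallback differentiates the two hydroxyls by protection; it sets out from 19 and returns at 26. Et3SiCl and imidazole give 2α,15-bis(triethylsilyloxy)labd-7-ene F11. Pyridinium p-toluenesulfonate in MeOH/CH2Cl2 at 0 °C removes the primary silyl ether selectively and gives 2α-(triethylsilyloxy)labd-7-en-15-ol F12. Mitsunobu esterification with 24 gives 2α-(triethylsilyloxy)labd-7-en-15-yl (Z)-4-(tert-butyldimethylsilyloxy)cinnamate F13. HF·pyridine in THF/pyridine removes both silyl groups and gives 26.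

**Step 15.** Most likely to go wrong is over-reduction to the saturated acid and partial Z-to-E isomerisation on the catalyst surface, both of which are hard to separate at the acid stage. The fallback builds the (Z)-alkene by olefination on the labdane ester; it sets out from 19 and 20 and returns at 25. Esterification of the C15 hydroxyl of 19 with 2-(diphenoxyphosphoryl)acetic acid under the Mitsunobu conditions of step 16 gives labd-7-ene-2α,15-diol 15-[(diphenoxyphosphoryl)acetate] F14. Z-selective Horner–Wadsworth–Emmons olefination of this diaryl phosphonoacetate with 20 (NaH, THF, −78 °C) gives 25.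

## Further compounds

F1 | step 11 | labd-8(17)-ene-2α,15-diyl diacetate | C=C1CC[C@H]2C(C)(C)C[C@H](OC(C)=O)C[C@]2(C)[C@H]1CC[C@H](C)CCOC(C)=O
F2 | step 11 | 17-nor-8-oxolabdane-2α,15-diyl diacetate | O=C1CC[C@H]2C(C)(C)C[C@H](OC(C)=O)C[C@]2(C)[C@H]1CC[C@H](C)CCOC(C)=O
F3 | step 11 | 2α,15-diacetoxy-17-norlabd-7-en-8-yl trifluoromethanesulfonate | O=S(=O)(OC1=CC[C@H]2C(C)(C)C[C@H](OC(C)=O)C[C@]2(C)[C@H]1CC[C@H](C)CCOC(C)=O)C(F)(F)F
F4 | step 9 | methyl (4R)-4-[(tert-butyldimethylsilyl)oxy]-2,6,6-trimethylcyclohex-1-ene-1-carboxylate | COC(=O)C1=C(C)C[C@@H](O[Si](C)(C)C(C)(C)C)CC1(C)C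
F5 | step 9 | {(4R)-4-[(tert-butyldimethylsilyl)oxy]-2,6,6-trimethylcyclohex-1-en-1-yl}methanol | OCC1=C(C)C[C@@H](O[Si](C)(C)C(C)(C)C)CC1(C)C
F6 | step 9 | {[(1R)-4-(bromomethyl)-3,5,5-trimethylcyclohex-3-en-1-yl]oxy}(tert-butyl)dimethylsilane | BrCC1=C(C)C[C@@H](O[Si](C)(C)C(C)(C)C)CC1(C)C
F7 | step 9 | tert-butyldimethyl{[(1R)-3,5,5-trimethyl-4-(phenylsulfonylmethyl)cyclohex-3-en-1-yl]oxy}silane | O=S(=O)(CC1=C(C)C[C@@H](O[Si](C)(C)C(C)(C)C)CC1(C)C)c1ccccc1
F8 | step 9 | (2E,6S)-8-[(tert-butyldimethylsilyl)oxy]-2,6-dimethyloct-2-en-1-ol | CC(C)(C)[Si](C)(C)OCC[C@@H](C)CC/C=C(\C)CO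
F9 | step 9 | {[(3S,6E)-8-bromo-3,7-dimethyloct-6-en-1-yl]oxy}(tert-butyl)dimethylsilane | CC(C)(C)[Si](C)(C)OCC[C@@H](C)CC/C=C(\C)CBr
F10 | step 9 | (2R,8E,13S)-2,15-bis[(tert-butyldimethylsilyl)oxy]-6-(phenylsulfonyl)-9,10-secolabda-5(10),8-diene (both C6 epimers) | CC(C)(C)[Si](C)(C)OCC[C@@H](C)CC/C=C(\C)CC(C1=C(C)C[C@@H](O[Si](C)(C)C(C)(C)C)CC1(C)C)S(=O)(=O)c1ccccc1
F11 | step 16 | 2α,15-bis(triethylsilyloxy)labd-7-ene | CC1=CC[C@H]2C(C)(C)C[C@H](O[Si](CC)(CC)CC)C[C@]2(C)[C@H]1CC[C@H](C)CCO[Si](CC)(CC)CC
F12 | step 16 | 2α-(triethylsilyloxy)labd-7-en-15-ol | CC1=CC[C@H]2C(C)(C)C[C@H](O[Si](CC)(CC)CC)C[C@]2(C)[C@H]1CC[C@H](C)CCO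
F13 | step 16 | 2α-(triethylsilyloxy)labd-7-en-15-yl (Z)-4-(tert-butyldimethylsilyloxy)cinnamate | CC1=CC[C@H]2C(C)(C)C[C@H](O[Si](CC)(CC)CC)C[C@]2(C)[C@H]1CC[C@H](C)CCOC(=O)/C=C\c1ccc(O[Si](C)(C)C(C)(C)C)cc1
F14 | step 15 | labd-7-ene-2α,15-diol 15-[(diphenoxyphosphoryl)acetate] | CC1=CC[C@H]2C(C)(C)C[C@H](O)C[C@]2(C)[C@H]1CC[C@H](C)CCOC(=O)CP(=O)(Oc1ccccc1)Oc1ccccc1
A1 | alternative 1 | methyl (2E,5R,8E,10Z)-5-(tert-butyldimethylsilyloxy)-3,7,7-trimethyl-10-(triethylsilyloxy)dodeca-2,8,10-trienoate | C/C=C(O[Si](CC)(CC)CC)/C=C/C(C)(C)C[C@H](O[Si](C)(C)C(C)(C)C)C/C(C)=C/C(=O)OC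
A2 | alternative 1 | methyl 2α-(tert-butyldimethylsilyloxy)-7-(triethylsilyloxy)drim-6-en-11-oate | C[C@H]1C(O[Si](CC)(CC)CC)=C[C@H]2C(C)(C)C[C@H](O[Si](C)(C)C(C)(C)C)C[C@]2(C)[C@H]1C(=O)OC
A3 | alternative 2 | 3-[(3S)-5-(benzyloxy)-3-methylpentyl]-4,6,6-trimethyl-4-(prop-2-yn-1-yl)bicyclo[3.1.1]heptan-2-one | O=C1[C@@H]2C[C@@H](C2(C)C)[C@](C)(CC#C)[C@H]1CC[C@H](C)CCOCc1ccccc1
A4 | alternative 2 | (13S)-15-benzyloxy-17-norlabdane-2,8-dione | O=C1CC[C@H]2C(C)(C)CC(=O)C[C@]2(C)[C@H]1CC[C@H](C)CCOCc1ccccc1
A5 | alternative 3 | (1R)-4-ethenyl-3,5,5-trimethylcyclohex-3-en-1-yl but-2-ynoate | CC#CC(=O)O[C@@H]1CC(C)=C(C=C)C(C)(C)C1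
A6 | alternative 3 | drima-5,8-dien-11,2α-olide | CC1=C2C(=O)O[C@@H]3C[C@@]2(C)C(=CC1)C(C)(C)C3
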